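## Analysis of the target

Numbering used throughout: bornane numbering for the terpene part (C1 = methyl-bearing bridgehead, C2 = oxygen-bearing carbon, C4 = other bridgehead, C6 = carbon bearing the benzylic CH2, C7 = CMe2). The arene is primed: C1' carries the ring oxygen, C2' the benzylic CH2, C3' and C5' the two other oxygens, and C4' and C6' are the remaining positions.

- The target 25 is a tetracycle. A fully substituted benzene ring (ring A) carries an isovaleryl ketone at C4', a formyl group at C6' and two chelated phenols. It is fused through a seven-membered oxepine (ring B: O, C1', C2', CH2, C6, C1, C2) to a 1,7,7-trimethylbicyclo[2.2.1]heptane.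
- There are four stereocentres, (1R,2S,4R,6S). C1 and C4 are tied to each other by the bicycle. The oxygen on C2 and the benzylic carbon on C6 are both endo, a 1,3-related pair on the concave face that the ortho-phenylene unit spans without strain.
- Sensitive groups are the aldehyde, the acidic phenols of a very electron-rich ring, and the secondary, neopentyl 2-bornyl aryl ether, which strong acid could ionise toward Wagner–Meerwein chemistry.
- The synthesis is hard for three reasons. Quaternary C1 lies between quaternary C7 and the oxygenated C2. A seven-membered ring must be closed onto a hindered bicycle. Formyl and isovaleryl must be placed on two aromatic positions that are both activated by three oxygens.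
- The strategy rests on the ring C1–C2–C3–C4–C5–C6. With a C5=C6 double bond written in, it is a cyclohexene. C1, C6, C5, C4 and C7 then form a 1,5,5-trisubstituted cyclopentadiene, and C2=C3 is a vinyl ether whose oxygen is already linked, through C1', C2' and the CH2, to the internal diene carbon C6.
- Ring B and the bicycle can therefore arise in one intramolecular [4+2] event, with a removable ester on C3 as the activating group.

## Retrosynthetic reasoning

**25 to 24.** The aryl–CHO bond is cut first. The aldehyde is the most sensitive group, and in 24 only C6' is unsubstituted, so a late electrophilic formylation has a single site. The forward reaction must formylate a free acylphloroglucinol monoether without touching the bornyl ether.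

**24 to 19 (through 23, 22, 20 and 21).** The two O–methyl bonds are cut next (24 to 23). Methyl ethers are the least intrusive oxygen protection for a Lewis-acid key step. The aryl–acyl bond follows. The acyl group belongs at C4', between the two methoxy groups, but C6' beside the ring oxygen is the more accessible site of 19. A bromine atom is therefore placed on C6' (20), the acid chloride 21 is forced to C4' (22), and the bromine is removed (23). Two extra steps buy an unambiguous substitution pattern.

**19 to 15 (through 17 and 16).** Two groups are added retrosynthetically: a carboxyl on C3 (17, its methyl ester 16) and a C5=C6 double bond (15). They turn the saturated bornane into the cyclohexene-with-acceptor pattern of a Diels–Alder adduct. In the forward direction the alkene is hydrogenated before the decarboxylation, because a C3 radical would otherwise cyclise onto C5=C6. The ester cleavage must avoid β-elimination of the aryloxide from C2. C6 becomes a stereocentre in 15 to 16; only the 6-endo CH2 keeps ring B closed.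

**15 to 14 (key disconnection).** C1–C2 and C3–C4 are cut. These are the two bonds that make the congested C1 and the second bridgehead, and cutting them also opens ring B, because the O–aryl–CH2 chain of 14 joins C2 to C6.

- Gained: two rings, two skeletal bonds, and C1, C2, C3 and C4 in one step.
- The tether leaves the oxygen no choice but endo, and the (E) geometry then puts the ester exo.
- Forward requirements: a donor-substituted acrylate must react with a hindered diene at its methyl-bearing terminus, and one enantiotopic diene face must be selected.
- One point needs care. Relative to ring B the C5=C6 bond of 15 is a bridgehead-type alkene (trans within the nine-membered perimeter C6–C5–C4–C3–C2–O–C1'–C2'–CH2). Some strain is therefore built into 15 and is released in the next step.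

**14 to 12 and 13.** The vinyl ether C–O bond is cut. Conjugate addition of the phenol 12 to the propiolate 13 gives the (E) isomer under amine catalysis.

**12 to 9 and 5 (through 11).** The benzylic C–C(sp2) bond is cut for a cross-coupling. The dienyl partner is an enol triflate (5) because it comes regiospecifically from a ketone. The benzyl partner is the nucleophile (from chloride 9), with the phenol masked as a silyl ether that fluoride removes without acid.

**9 to 6 and 5 to 1.** These are functional-group changes (9 from 8, 7 and the aldehyde 6; 5 from 3 and the enone 1). In 1 only C5 is enolisable, so methylation and triflation are regiospecific. The quaternary ring carbon blocks the hydrogen shifts that scramble ordinary cyclopentadienes.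

## Alternatives that were turned down

**Alternative 1: remote C–H etherification on a preformed bornane.**
- Disconnection: the C2–O bond of a simplified ether, leading to the 6-endo-hydroxymethyl bornane A1, which would come from the less common enantiomer of the chiral-pool bornanone by homologation.
- Forward key step: the hypoiodite of A1 is photolysed. The alkoxy radical removes the 2-endo hydrogen through a six-membered transition state, and oxidation with ring closure gives the oxolane A2.
- For it: all stereocentres come from the chiral pool. The hydrogen transfer uses the same endo 1,3-relationship that the target bridges. The reaction type is established.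
- Against it: A2 is not a substructure of 25. Its CH2–O bond must be broken again, and both bonds to the arene still have to be made. The step secures only the oxidation level and configuration of C2, and a second, uncertain annulation remains.
- Comparison: on absolute stereocontrol and precedent this alternative is stronger. The chosen strategy offers instead a single step that forms both rings with the arene already in place, from achiral materials, in fewer steps.

**Alternative 2: keteniminium [2+2], then ring expansion.**
- Disconnection: C3 is excised from a bornan-2-one to give the bicyclo[2.1.1]hexanone A4. This is cut at C1–C2 and C4–C7 to the acyclic amide A3, which carries C6 as its only stereocentre.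
- Forward key step: electrophilic activation of A3 gives a keteniminium ion that adds across the tetrasubstituted alkene in the crossed sense. Hydrolysis gives A4. Ring expansion, reduction to the endo alcohol and an aryl C–O coupling would follow.
- For it: every step is of a known type, and C6 is set early by routine chemistry.
- Against it:
  - the [2+2] must bond C4 to the fully substituted C7 beside quaternary C1;
  - the crossed against fused sense has no electronic bias for a tetrasubstituted alkene;
  - the ring expansion must be regioselective;
  - hydride reduction of such ketones favours the exo alcohol, the wrong epimer;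
  - the final etherification must close a seven-membered ring at a neopentyl alkoxide;
  - at least five operations separate A4 from the closed tetracycle.
- Comparison: it is stronger on step-by-step precedent. The chosen route is shorter from key step to core (three steps) and sets C2 through the tether instead of through a reduction with the wrong intrinsic preference.

**Alternative 3: one-step arene annulation onto a bromomethyl borneol.**
- Disconnection: aryl–CH2 and aryl–O together, leading to the aryl iodide A5 and the bromo alcohol A6.
- Forward key step: a Catellani-type reaction under palladium catalysis with a strained bicyclic alkene as transient mediator. The ortho C–H of A5 is alkylated by the bromide of A6, and the ipso carbon then couples with the C2 alkoxide to give A7.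
- For it: it is the most convergent union. The stereocentres come from the chiral pool. The ester of A7 already marks the formyl carbon, so the arene pattern is settled by construction. On that point it is clearly stronger than the chosen route, which needs a blocking bromine.
- Against it:
  - the bromide is β-branched and on the concave face, so its oxidative addition to the palladacycle is slow;
  - the terminating C–O bond must close a seven-membered ring from a hindered secondary alkoxide, where β-hydride loss and simple ipso reduction compete;
  - A6 itself needs a long chiral-pool sequence, in practice through a compound like A2.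
- Comparison: the chosen strategy offers a terpene half made in two steps from a commercial enone, and a key step whose regio- and endo-selectivity are enforced by the tether.

Key step: step 9

Assumption: the enantiomer of the oxazaborolidinium cation that steers C4 of the diene to the Re face of C3 of the boron-bound acrylate is found in a first screen, and the route is written for it.

## Route

Step 1
Reactants: 1 4,4-dimethylcyclopent-2-en-1-one
Product: 3 racemic 4,4,5-trimethylcyclopent-2-en-1-one, via lithium dienolate 2 (not isolated)
Conditions: LiN(i-Pr)2, THF, −78 °C; MeI, −78 → 0 °C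
Reagents that add atoms: iodomethane, CI
Why: Only C5 of 1 is enolisable (C4 is quaternary), so kinetic deprotonation gives the cross-conjugated dienolate 2 regiospecifically and enolate alkylation installs the future C1 methyl; the new stereocentre is racemic and is erased in step 2.

Step 2
Reactants: 3 racemic 4,4,5-trimethylcyclopent-2-en-1-one
Product: 5 2,3,3-trimethylcyclopenta-1,4-dien-1-yl trifluoromethanesulfonate, via potassium dienolate 4 (not isolated)
Conditions: KN(SiMe3)2, THF, −78 °C; PhN(SO2CF3)2, −78 → 0 °C
Reagents that add atoms: N-phenylbis(trifluoromethanesulfonimide), O=S(=O)(N(c1ccccc1)S(=O)(=O)C(F)(F)F)C(F)(F)F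
Why: Enol triflate formation at the single remaining α-hydrogen gives a 1,3-diene whose sp3 carbon is quaternary, so it cannot tautomerise and its gem-dimethyl group slows dimerisation.

Step 3
Reactants: 6 2-hydroxy-4,6-dimethoxybenzaldehyde
Product: 7 2-[(tert-butyldimethylsilyl)oxy]-4,6-dimethoxybenzaldehyde
Conditions: t-BuMe2SiCl, imidazole, DMAP (cat.), DMF, 23 °C
Reagents that add atoms: tert-butyldimethylsilyl chloride, CC(C)(C)[Si](C)(C)Cl
Why: Silyl ether formation masks the phenol for the hydride, halide and organozinc steps and can later be removed by fluoride without acid, which the diene would not tolerate.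

Step 4
Reactants: 7 2-[(tert-butyldimethylsilyl)oxy]-4,6-dimethoxybenzaldehyde
Product: 8 {2-[(tert-butyldimethylsilyl)oxy]-4,6-dimethoxyphenyl}methanol
Conditions: NaBH4, THF/MeOH, 0 °C
Reagents that add atoms: none
Why: Borohydride reduction of the aryl aldehyde; the low temperature and neutral work-up keep the silyl group from migrating to the benzylic oxygen.

Step 5
Reactants: 8 {2-[(tert-butyldimethylsilyl)oxy]-4,6-dimethoxyphenyl}methanol
Product: 9 tert-butyl[2-(chloromethyl)-3,5-dimethoxyphenoxy]dimethylsilane
Conditions: PPh3, N-chlorosuccinimide, THF, −20 → 0 °C; used crude at once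
Reagents that add atoms: N-chlorosuccinimide, O=C1CCC(=O)N1Cl
Why: Appel-type chlorination under neutral conditions, needed because this ortho/para-trioxygenated benzylic system ionises readily under acid.

Step 6
Reactants: 9 tert-butyl[2-(chloromethyl)-3,5-dimethoxyphenoxy]dimethylsilane; 5 2,3,3-trimethylcyclopenta-1,4-dien-1-yl trifluoromethanesulfonate
Product: 11 tert-butyl{3,5-dimethoxy-2-[(2,3,3-trimethylcyclopenta-1,4-dien-1-yl)methyl]phenoxy}dimethylsilane, via benzylzinc chloride 10 (not isolated)
Conditions: Zn dust, LiCl, THF, 23 °C; then 5, Pd(OAc)2 (2 mol %), SPhos (4 mol %), THF, 23 → 45 °C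
Reagents that add atoms: none
Why: LiCl-assisted zinc insertion into the benzylic C–Cl bond gives 10, and Negishi coupling with the alkenyl triflate under a biarylphosphine-ligated zerovalent palladium catalyst forms the benzylic C–C6 bond; the benzyl partner has no β-hydrogen and the silyl ether is inert to the zinc reagent.

Step 7
Reactants: 11 tert-butyl{3,5-dimethoxy-2-[(2,3,3-trimethylcyclopenta-1,4-dien-1-yl)methyl]phenoxy}dimethylsilane
Product: 12 3,5-dimethoxy-2-[(2,3,3-trimethylcyclopenta-1,4-dien-1-yl)methyl]phenol
Conditions: Bu4NF, THF, 0 °C; aq. NH4Cl
Reagents that add atoms: none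
Why: Fluoride cleavage of the aryl silyl ether; no acid touches the diene.

Step 8
Reactants: 12 3,5-dimethoxy-2-[(2,3,3-trimethylcyclopenta-1,4-dien-1-yl)methyl]phenol; 13 methyl propiolate
Product: 14 methyl (E)-3-{3,5-dimethoxy-2-[(2,3,3-trimethylcyclopenta-1,4-dien-1-yl)methyl]phenoxy}acrylate
Conditions: DABCO (10 mol %), CH2Cl2, 0 → 23 °C
Reagents that add atoms: none
Why: Amine-catalysed conjugate addition (oxa-Michael) of the phenol to the propiolate; the pathway through the ammonium allenolate should give the (E)-β-aryloxyacrylate.

Step 9
Reactants: 14 methyl (E)-3-{3,5-dimethoxy-2-[(2,3,3-trimethylcyclopenta-1,4-dien-1-yl)methyl]phenoxy}acrylate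
Product: 15 methyl ester cycloadduct (born-5-ene bridged from the endo oxygen on C2 to C6 by the 3',5'-dimethoxy-1',2'-phenylene-CH2 unit; CO2Me exo on C3; C1, C2 and C4 configured as in 25)
Conditions: [C24H25BNO][N(SO2CF3)2] (20 mol %, the one enantiomer that gives 15; N-protonated oxazaborolidine from α,α-diphenylprolinol and o-tolylboronic acid, made with a slight deficit of HN(SO2CF3)2), CH2Cl2, −40 → 0 °C
Reagents that add atoms: none
Why: Proposed new method: the boron of the cationic oxazaborolidine binds the ester carbonyl of 14, lowers the LUMO of the otherwise deactivated β-aryloxyacrylate, and a concerted asynchronous [4+2] joins the diene C1=C6–C5=C4 to C2=C3, forming C1–C2 and C3–C4. The closest known chemistry is the type 2 intramolecular Diels–Alder reaction (tether on an internal diene carbon, four-atom link, bridgehead-type alkene in the product) and the oxazaborolidinium-catalysed addition of acrylates to cyclopentadienes. The six-membered carbocycle closes by the cycloaddition itself and, with C7, becomes the norbornene; the oxepine closes as the tether ring, because the O–aryl–CH2 chain joins C2 to C6 as soon as C1–C2 exists (a bicyclo[4.3.1] arrangement of cyclohexene and tether). At C2 the oxygen must lie endo, under C6, since the tether cannot reach from the exo side, and at C3 the ester is trans to that oxygen, hence exo, by the (E) geometry and suprafacial addition. C1 and C4 follow from which enantiotopic face of the diene the tethered acrylate takes, and that is the choice of the catalyst, which should direct C4 to the Re face of C3 of the bound s-trans ester. Regiochemistry (C2 to the methyl-bearing C1) is fixed by the tether length, the reverse orientation being out of reach. The diene cannot isomerise because C7 is quaternary, so the competing channels are a racemic background reaction and acid-promoted reactions of the diene, which the deficit of strong acid keeps down. The C5=C6 bond formed is a bridgehead-type alkene relative to the oxepine (trans in the nine-membered perimeter), strained but of the kind this class of cycloaddition delivers.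

Step 10
Reactants: 15 methyl ester cycloadduct
Product: 16 saturated methyl ester, bornane (1R,2S,3R,4R,6S) (H on C6 exo, benzylic CH2 endo, CO2Me exo on C3)
Conditions: Mn(dpm)3 (10 mol %; dpm = dipivaloylmethanate, C11H19O2), PhSiH3, t-BuOOH, i-PrOH, 23 °C
Reagents that add atoms: none
Why: Metal-hydride hydrogen-atom-transfer hydrogenation: the manganese hydride gives H to the less substituted C5, and the tertiary C6 radical takes its second hydrogen on the exo face because only the 6-endo CH2 keeps the oxepine closed without strain. The radical path needs no metal surface on the alkene face shielded by the C7 methyl and releases the strain of the bridgehead-type alkene.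

Step 11
Reactants: 16 saturated methyl ester
Product: 17 carboxylic acid, bornane (1R,2S,3R,4R,6S)
Conditions: Me3SnOH, ClCH2CH2Cl, 80 °C; 1 M HCl wash
Reagents that add atoms: trimethyltin hydroxide, C[Sn](C)(C)O
Why: Tin hydroxide-mediated ester cleavage under near-neutral conditions, chosen because the ester is β to an aryloxy leaving group and hydroxide could trigger E1cB loss of the phenoxide; the configuration at C3 is erased in step 12 in any case.

Step 12
Reactants: 17 carboxylic acid
Product: 19 3',5'-dimethoxy tetracyclic core, bornane (1R,2S,4R,6S), via thiohydroxamate ester 18 (not isolated)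
Conditions: N-hydroxypyridine-2-thione, DCC, DMAP (cat.), CH2Cl2, 0 → 23 °C, dark; then t-BuSH, visible light, 23 °C
Reagents that add atoms: none
Why: Barton reductive decarboxylation: the O-acyl thiohydroxamate fragments to the C3 radical, which takes hydrogen from the thiol faster than it can expel the β-aryloxy group. The alkene is already saturated, so no homoallyl radical cyclisation can occur.

Step 13
Reactants: 19 3',5'-dimethoxy tetracyclic core
Product: 20 6'-bromo derivative of 19 (bromine beside the ring oxygen)
Conditions: N-bromosuccinimide (1.0 equiv), MeCN, −30 → 0 °C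
Reagents that add atoms: N-bromosuccinimide, O=C1CCC(=O)N1Br
Why: Electrophilic aromatic bromination. Both free positions are activated by three oxygens, but C6' is the more accessible, because the C3' methoxy group is forced by the neighbouring benzylic carbon to turn its methyl toward C4'. This is the preference known for 5,7-dialkoxychromans and flavans, which react beside the ring oxygen. The bromine serves as a blocking group.

Step 14
Reactants: 20 6'-bromo derivative of 19; 21 3-methylbutanoyl chloride
Product: 22 6'-bromo-4'-(3-methylbutanoyl) derivative of 19
Conditions: TiCl4, CH2Cl2, −20 → 0 °C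
Reagents that add atoms: none
Why: Friedel–Crafts acylation at the only remaining aromatic C–H, between the two methoxy groups; the endo 2-bornyl aryl ether has no σ-assistance for ionisation and is closed to SN2, so it should survive this Lewis acid at low temperature.

Step 15
Reactants: 22 6'-bromo-4'-(3-methylbutanoyl) derivative of 19
Product: 23 4'-(3-methylbutanoyl)-3',5'-dimethoxy tetracycle
Conditions: H2 (1 atm), Pd/C, Et3N, EtOAc/MeOH, 23 °C
Reagents that add atoms: none
Why: Hydrogenolysis of the aryl bromide over palladium with base; the twisted, doubly ortho-substituted aryl ketone is not reduced under these conditions.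

Step 16
Reactants: 23 4'-(3-methylbutanoyl)-3',5'-dimethoxy tetracycle
Product: 24 3',5'-dihydroxy-4'-(3-methylbutanoyl) tetracycle
Conditions: BBr3, CH2Cl2, −78 → 0 °C; H2O
Reagents that add atoms: none
Why: Lewis-acid ether cleavage: both methoxy groups are ortho to the ketone and are cleaved through boron chelates by bromide attack at methyl; the ring ether carbon is secondary, neopentyl and endo, so neither SN2 nor assisted ionisation competes.

Step 17
Reactants: 24 3',5'-dihydroxy-4'-(3-methylbutanoyl) tetracycle
Product: 25 target CNP0246493.1 (6'-formyl-3',5'-dihydroxy-4'-(3-methylbutanoyl) tetracycle, bornane (1R,2S,4R,6S))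
Conditions: POCl3, DMF, EtOAc, 0 → 23 °C; then H2O, 50 °C
Reagents that add atoms: N,N-dimethylformamide, CN(C)C=O; water, O
Why: Vilsmeier–Haack formylation of the acylphloroglucinol monoether at its single free position, followed by hydrolysis of the iminium salt; bringing in the aldehyde last exposes it to no further reagent.

## Compound list

1 | 4,4-dimethylcyclopent-2-en-1-one | CC1(C)CC(=O)C=C1 | starting material
2 | lithium 3,3-dimethylcyclopenta-1,4-dien-1-olate | [Li+].[O-]C1=CC(C)(C)C=C1 | intermediate (not isolated)
3 | racemic 4,4,5-trimethylcyclopent-2-en-1-one | CC1C(=O)C=CC1(C)C | intermediate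
4 | potassium 2,3,3-trimethylcyclopenta-1,4-dien-1-olate | [K+].[O-]C1=C(C)C(C)(C)C=C1 | intermediate (not isolated)
5 | 2,3,3-trimethylcyclopenta-1,4-dien-1-yl trifluoromethanesulfonate | CC1=C(OS(=O)(=O)C(F)(F)F)C=CC1(C)C | intermediate
6 | 2-hydroxy-4,6-dimethoxybenzaldehyde | COc1cc(O)c(C=O)c(OC)c1 | starting material
7 | 2-[(tert-butyldimethylsilyl)oxy]-4,6-dimethoxybenzaldehyde | COc1cc(O[Si](C)(C)C(C)(C)C)c(C=O)c(OC)c1 | intermediate
8 | {2-[(tert-butyldimethylsilyl)oxy]-4,6-dimethoxyphenyl}methanol | COc1cc(O[Si](C)(C)C(C)(C)C)c(CO)c(OC)c1 | intermediate
9 | tert-butyl[2-(chloromethyl)-3,5-dimethoxyphenoxy]dimethylsilane | COc1cc(O[Si](C)(C)C(C)(C)C)c(CCl)c(OC)c1 | intermediate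
10 | {2-[(tert-butyldimethylsilyl)oxy]-4,6-dimethoxybenzyl}zinc chloride | COc1cc(O[Si](C)(C)C(C)(C)C)c(C[Zn]Cl)c(OC)c1 | intermediate (not isolated)
11 | tert-butyl{3,5-dimethoxy-2-[(2,3,3-trimethylcyclopenta-1,4-dien-1-yl)methyl]phenoxy}dimethylsilane | COc1cc(O[Si](C)(C)C(C)(C)C)c(CC2=C(C)C(C)(C)C=C2)c(OC)c1 | intermediate
12 | 3,5-dimethoxy-2-[(2,3,3-trimethylcyclopenta-1,4-dien-1-yl)methyl]phenol | COc1cc(O)c(CC2=C(C)C(C)(C)C=C2)c(OC)c1 | intermediate
13 | methyl propiolate | C#CC(=O)OC | starting material
14 | methyl (E)-3-{3,5-dimethoxy-2-[(2,3,3-trimethylcyclopenta-1,4-dien-1-yl)methyl]phenoxy}acrylate | COC(=O)/C=C/Oc1cc(OC)cc(OC)c1CC1=C(C)C(C)(C)C=C1 | intermediate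
15 | methyl ester cycloadduct: oxepine-bridged born-5-ene, O endo on C2, CO2Me exo on C3 | c1c(OC)cc2c(c1OC)CC1=C[C@@H]3[C@@H](C(=O)OC)[C@H](O2)[C@@]1(C)C3(C)C | intermediate
16 | saturated methyl ester, bornane (1R,2S,3R,4R,6S) | c1c(OC)cc2c(c1OC)C[C@@H]1C[C@@H]3[C@@H](C(=O)OC)[C@H](O2)[C@@]1(C)C3(C)C | intermediate
17 | carboxylic acid, bornane (1R,2S,3R,4R,6S) | c1c(OC)cc2c(c1OC)C[C@@H]1C[C@@H]3[C@@H](C(=O)O)[C@H](O2)[C@@]1(C)C3(C)C | intermediate
18 | 2-thioxopyridin-1(2H)-yl ester of 17 | c1c(OC)cc2c(c1OC)C[C@@H]1C[C@@H]3[C@@H](C(=O)ON4C=CC=CC4=S)[C@H](O2)[C@@]1(C)C3(C)C | intermediate (not isolated)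
19 | 3',5'-dimethoxy tetracyclic core, bornane (1R,2S,4R,6S) | c1c(OC)cc2c(c1OC)C[C@@H]1C[C@@H]3C[C@H](O2)[C@@]1(C)C3(C)C | intermediate
20 | 6'-bromo-3',5'-dimethoxy tetracycle | c1c(OC)c(Br)c2c(c1OC)C[C@@H]1C[C@@H]3C[C@H](O2)[C@@]1(C)C3(C)C | intermediate
21 | 3-methylbutanoyl chloride | CC(C)CC(Cl)=O | starting material
22 | 6'-bromo-3',5'-dimethoxy-4'-(3-methylbutanoyl) tetracycle | CC(C)CC(=O)c1c(OC)c(Br)c2c(c1OC)C[C@@H]1C[C@@H]3C[C@H](O2)[C@@]1(C)C3(C)C | intermediate
23 | 3',5'-dimethoxy-4'-(3-methylbutanoyl) tetracycle | CC(C)CC(=O)c1c(OC)cc2c(c1OC)C[C@@H]1C[C@@H]3C[C@H](O2)[C@@]1(C)C3(C)C | intermediate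
24 | 3',5'-dihydroxy-4'-(3-methylbutanoyl) tetracycle | CC(C)CC(=O)c1c(O)cc2c(c1O)C[C@@H]1C[C@@H]3C[C@H](O2)[C@@]1(C)C3(C)C | intermediate
25 | CNP0246493.1, 6'-formyl-3',5'-dihydroxy-4'-(3-methylbutanoyl) tetracycle, bornane (1R,2S,4R,6S) | CC(C)CC(=O)c1c(O)c(C=O)c2c(c1O)C[C@@H]1C[C@@H]3C[C@H](O2)[C@@]1(C)C3(C)C | target

## Step count and risk

Total: 17 steps. Longest linear sequence: 15 steps (6 to 25, steps 3–17); the diene branch (steps 1–2) joins at step 6.

**Step 9 (key step).**
- Most likely failure: loss of turnover and of enantioface control. The ester with its bulky boron cation must sit exo beside the syn methyl on C7, the aryl ethers can hold part of the catalyst, and strain builds up in the bridgehead-type alkene. A slow catalysed path can then be overtaken by a racemic, acid-promoted one.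
- Fallback (auxiliary control with a small achiral Lewis acid, both known reaction types), from 12, returning at 17:
  - Conjugate addition of 12, under the conditions of step 8, to the propiolate of (R)-pantolactone, (3R)-4,4-dimethyl-2-oxooxolan-3-yl prop-2-ynoate F1 (from propiolic acid, (R)-pantolactone and DCC), should give the auxiliary-bearing (E)-aryloxyacrylate F2.
  - With TiCl4 in CH2Cl2 at −40 → 0 °C the two ester carbonyls chelate titanium, as in the established auxiliary-controlled Diels–Alder reactions of such acrylates. The same tethered cycloaddition should then run under this compact Lewis acid.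
  - The diastereomeric adducts differ in the configuration of the bornene and are separable. The one configured as 15 is the pantolactone ester F3. The other enantiomer of the auxiliary is taken if induction runs the wrong way.
  - Hydrogenation as in step 10 gives the saturated pantolactone ester F4. LiOH/H2O2 in THF/H2O at 0 °C cleaves this activated ester quickly to 17.

**Step 6.**
- Most likely failure: ionisation and Wurtz-type homocoupling of the very electron-rich benzylic chloride during zinc insertion, and slow coupling at the tetrasubstituted alkenyl triflate.
- Fallback (roles inverted, no benzylic halide and no organozinc), from 5 and 8, returning at 11: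
  - Miyaura borylation of 5 (B2pin2, PdCl2(dppf), KOAc, dioxane, 80 °C) gives the dienyl pinacol boronate F5.
  - 8 is converted with methyl chloroformate and pyridine into the benzylic methyl carbonate F6.
  - Suzuki–Miyaura coupling of F5 with F6 ([Pd(C3H5)Cl]2, 1,5-bis(diphenylphosphino)pentane, K2CO3, DMF, 80 °C) proceeds through an η3-benzylpalladium intermediate, which the electron-rich ring favours, and gives 11.

**Step 11.**
- Most likely failure: β-elimination of the aryloxide, which opens the oxepine, if the hindered exo ester needs forcing conditions.
- Fallback (redox detour that never exposes the ester to a hydroxide base), from 16, returning at 17: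
  - LiAlH4 in THF at 0 °C reduces 16 to the primary alcohol F7.
  - Dess–Martin periodinane buffered with NaHCO3 gives the aldehyde F8.
  - Pinnick oxidation (NaClO2, NaH2PO4, 2-methyl-2-butene, t-BuOH/H2O) gives 17.

**Step 13.**
- Most likely failure: poor site selectivity between C6' and C4', since the steric argument is by analogy with six-membered ring ethers.
- Fallback (both bromides are used), from 19, returning at 23:
  - The bromides are separated. 20 continues through steps 14 and 15.
  - The 4'-bromo isomer F9 is subjected to halogen–lithium exchange (t-BuLi, THF, −78 °C) and acylated with N-methoxy-N,3-dimethylbutanamide. This gives 23 directly, where the two streams meet.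

## Further compounds

F1 | step 9 | (3R)-4,4-dimethyl-2-oxooxolan-3-yl prop-2-ynoate | C#CC(=O)O[C@H]1C(=O)OCC1(C)C
F2 | step 9 | (3R)-4,4-dimethyl-2-oxooxolan-3-yl (E)-3-{3,5-dimethoxy-2-[(2,3,3-trimethylcyclopenta-1,4-dien-1-yl)methyl]phenoxy}acrylate | O=C(/C=C/Oc1cc(OC)cc(OC)c1CC1=C(C)C(C)(C)C=C1)O[C@H]1C(=O)OCC1(C)C
F3 | step 9 | (R)-pantolactone ester analogue of 15 | c1c(OC)cc2c(c1OC)CC1=C[C@@H]3[C@@H](C(=O)O[C@H]4C(=O)OCC4(C)C)[C@H](O2)[C@@]1(C)C3(C)C
F4 | step 9 | (R)-pantolactone ester analogue of 16 | c1c(OC)cc2c(c1OC)C[C@@H]1C[C@@H]3[C@@H](C(=O)O[C@H]4C(=O)OCC4(C)C)[C@H](O2)[C@@]1(C)C3(C)C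
F5 | step 6 | 4,4,5,5-tetramethyl-2-(2,3,3-trimethylcyclopenta-1,4-dien-1-yl)-1,3,2-dioxaborolane | CC1=C(B2OC(C)(C)C(C)(C)O2)C=CC1(C)C
F6 | step 6 | {2-[(tert-butyldimethylsilyl)oxy]-4,6-dimethoxybenzyl} methyl carbonate | COC(=O)OCc1c(O[Si](C)(C)C(C)(C)C)cc(OC)cc1OC
F7 | step 11 | primary alcohol from 16 (CH2OH exo on C3) | c1c(OC)cc2c(c1OC)C[C@@H]1C[C@@H]3[C@@H](CO)[C@H](O2)[C@@]1(C)C3(C)C
F8 | step 11 | aldehyde from F7 (CHO exo on C3) | c1c(OC)cc2c(c1OC)C[C@@H]1C[C@@H]3[C@@H](C=O)[C@H](O2)[C@@]1(C)C3(C)C
F9 | step 13 | 4'-bromo-3',5'-dimethoxy tetracycle (regioisomer of 20) | Brc1c(OC)cc2c(c1OC)C[C@@H]1C[C@@H]3C[C@H](O2)[C@@]1(C)C3(C)C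
A1 | alternative 1 | endo-(1,7,7-trimethylbicyclo[2.2.1]heptan-2-yl)methanol (CH2OH on C6 in target numbering) | OC[C@@H]1C[C@@H]2CC[C@@]1(C)C2(C)C
A2 | alternative 1 | oxolane bridging C2 and the CH2 on C6 | C1[C@@H]2C[C@@H]3C[C@H](O1)[C@@]2(C)C3(C)C
A3 | alternative 2 | 4-(2-bromo-4,6-dimethoxybenzyl)-5,6-dimethyl-1-(pyrrolidin-1-yl)hept-5-en-1-one | COc1cc(OC)c(C[C@@H](C(C)=C(C)C)CCC(=O)N2CCCC2)c(Br)c1
A4 | alternative 2 | 2-(2-bromo-4,6-dimethoxybenzyl)-1,6,6-trimethylbicyclo[2.1.1]hexan-5-one | COc1cc(OC)c(C[C@@H]2C[C@@H]3C(=O)[C@@]2(C)C3(C)C)c(Br)c1
A5 | alternative 3 | methyl 2-iodo-4,6-dimethoxybenzoate | COC(=O)c1c(I)cc(OC)cc1OC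
A6 | alternative 3 | 6-endo-(bromomethyl)borneol | BrC[C@@H]1C[C@@H]2C[C@H](O)[C@@]1(C)C2(C)C
A7 | alternative 3 | tetracyclic core with CO2Me at the future formyl carbon | c1c(OC)c(C(=O)OC)c2c(c1OC)C[C@@H]1C[C@@H]3C[C@H](O2)[C@@]1(C)C3(C)C
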